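**Strategy.** The oxolane ring is numbered O1, C2 (trimethoxyphenyl), C3 (hydroxymethyl carbon C3a), C4 (benzylic carbon C4a), C5. Everything rests on cutting C2–C3. The C2–H bond, flanked by O1 and the aryl ring, sits in a 1,5 relationship to C3, so a rhodium carbene at C3 of a γ-lactone (carbonyl C3a, ring CH2 C4a) can insert into it. That one operation forms C2–C3, closes the oxolane cis-fused to the lactone and relays the single centre C4 to C3 and C2. Its precursor is an α-diazo-γ-butyrolactone whose β-carbon carries a (3,4,5-trimethoxybenzyloxy)methyl arm. The lactone is then opened to attach the veratryl ring at C4a.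

Key step: step 4

Remark (assumption): (R)-paraconic acid is taken as a purchasable enantiopure acid; the rhodium step by itself is expected to leave the aryl group on the concave face of the bicycle, so the convex epimer is reached by Lewis-acid equilibration in the same flask.

**Step 1**
Reactants: 1 (R)-paraconic acid
Product: 2 (4S)-4-(hydroxymethyl)oxolan-2-one
Conditions: BH3·SMe2, THF, 0 °C to rt; MeOH
Reagents that add atoms: none
Why: Borane reduction of a carboxylic acid (through its acyloxyborane) is much faster than reduction of the lactone, so only the acid carbon becomes CH2OH; the stereocentre is untouched (R becomes S by priority only), and the neutral conditions avoid the base-induced translactonisation that would swap the two CH2O arms and racemise 2.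

**Step 2**
Reactants: 2 (4S)-4-(hydroxymethyl)oxolan-2-one; 3 3,4,5-trimethoxybenzyl bromide
Product: 4 (4S)-4-{[(3,4,5-trimethoxyphenyl)methoxy]methyl}oxolan-2-one
Conditions: Ag2O, 4 Å molecular sieves, CH2Cl2, rt, dark
Reagents that add atoms: none
Why: Silver-oxide-promoted Williamson-type etherification, in which Ag2O pulls bromide from the reactive benzylic bromide and takes up the proton without forming a free alkoxide, so the primary alcohol is alkylated while the lactone neither opens nor translactonises; no stereocentre is formed or disturbed.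

**Step 3**
Reactants: 4 (4S)-4-{[(3,4,5-trimethoxyphenyl)methoxy]methyl}oxolan-2-one
Product: 6 (4S)-3-diazo-4-{[(3,4,5-trimethoxyphenyl)methoxy]methyl}oxolan-2-one, via trifluoroacetyl lactone 5 (not isolated)
Conditions: LiN(SiMe3)2, THF, −78 °C, then CF3CO2CH2CF3; cold dilute HCl work-up; crude 5, 4-acetamidobenzenesulfonyl azide, Et3N, H2O (1 equiv), MeCN, rt
Reagents that add atoms: 2,2,2-trifluoroethyl trifluoroacetate, FC(F)(F)COC(=O)C(F)(F)F (trifluoroacetyl group, kept only in 5); 4-acetamidobenzenesulfonyl azide, CC(=O)Nc1ccc(cc1)S(=O)(=O)N=[N+]=[N-] (the two diazo nitrogens of 6)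
Why: Claisen-type trifluoroacetylation of the lactone α-carbon followed by Regitz-type diazo transfer, in which the trifluoroacetyl group leaves on the sulfonamide nitrogen (detrifluoroacetylative diazo transfer), is the standard way to put a diazo group next to a lactone carbonyl that is too weakly acidic for direct transfer; C4 lies outside the enolised position and keeps its configuration.

**Step 4**
Reactants: 6 (4S)-3-diazo-4-{[(3,4,5-trimethoxyphenyl)methoxy]methyl}oxolan-2-one
Product: 8 (1R,5S,8R)-8-(3,4,5-trimethoxyphenyl)-3,7-dioxabicyclo[3.3.0]octan-2-one (cis-fused, aryl on the convex face), via concave-aryl lactone 7 (not isolated)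
Conditions: Rh2(OAc)4 (2 mol%), CH2Cl2, 40 °C, 6 added slowly; then BF3·OEt2 (0.3 equiv), 0 °C to rt
Reagents that add atoms: none
Why: Rh2(OAc)4 (divalent rhodium) expels N2 from 6 to give an electrophilic rhodium carbene at C3, whose empty orbital takes up the C2–H bond of the benzylic ether in a concerted, hydride-transfer-like three-centre transition state that makes C2–C3; the closest known reaction type is the dirhodium-catalysed intramolecular 1,5 C–H insertion of α-diazo lactones and esters next to an ether oxygen. The oxolane ring (O1, C2, C3, C4, C5) is closed by this 1,5-insertion through a six-centre array that counts the migrating hydrogen, the normal five-ring mode for such carbenes. C3 is set by C4: a trans-fused 3,7-dioxabicyclo[3.3.0]octanone is too strained, so the new C–C bond must form on the face that carries the CH2O side chain and the ring fusion is cis. C2 is set in two stages: in the insertion transition state the aryl group is expected to turn away from the acetate wall of the catalyst and so to sit on the concave face (7), and BF3·OEt2, added once gas evolution has ended, reversibly ionises the benzylic C2–O1 bond so that reclosure should settle the aryl group on the less crowded, lower-energy convex face, trans to the lactone carbonyl carbon C3a (8). The step needs chemoselectivity for the C2–H bond over a 1,2-hydride shift from C4, attack on the electron-rich arene and oxonium ylide formation; the double activation of C2–H by O1 and the aryl ring, its 1,5 position and the four-membered ring that attack by O1 would require secure this, while slow addition keeps carbene dimerisation down.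

**Step 5**
Reactants: 8 (1R,5S,8R)-8-(3,4,5-trimethoxyphenyl)-3,7-dioxabicyclo[3.3.0]octan-2-one
Product: 10 methyl (2R,3R,4R)-4-(hydroxymethyl)-2-(3,4,5-trimethoxyphenyl)oxolane-3-carboxylate, via potassium carboxylate 9 (not isolated)
Conditions: KOH (1.0 equiv), MeOH/H2O, 0 °C to rt; evaporate; MeI, DMF, 0 °C; crude product used at once
Reagents that add atoms: potassium hydroxide, [K+].[OH-]; iodomethane, CI
Why: Saponification opens the lactone to the carboxylate, which cannot relactonise while it is a salt, and SN2 O-methylation of that carboxylate with MeI in DMF is far faster than alkylation of the neutral primary hydroxyl, so C3a ends as the ester and C4a as the free alcohol; no stereocentre is involved, the carbon α to a carboxylate not being acidic under these conditions.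

**Step 6**
Reactants: 10 methyl (2R,3R,4R)-4-(hydroxymethyl)-2-(3,4,5-trimethoxyphenyl)oxolane-3-carboxylate
Product: 11 methyl (2R,3R,4S)-4-(iodomethyl)-2-(3,4,5-trimethoxyphenyl)oxolane-3-carboxylate
Conditions: PPh3, I2, imidazole, CH2Cl2, 0 °C
Reagents that add atoms: iodine, II
Why: Appel-type iodination, in which the primary hydroxyl becomes an alkoxyphosphonium ion that iodide displaces by SN2 at C4a within minutes at 0 °C, faster than the hydroxy ester can close back to the lactone, and the ester carbonyl is too poor a nucleophile to interfere; the configuration at C4 is unchanged (its descriptor becomes S by priority only).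

**Step 7**
Reactants: 11 methyl (2R,3R,4S)-4-(iodomethyl)-2-(3,4,5-trimethoxyphenyl)oxolane-3-carboxylate; 12 4-bromo-1,2-dimethoxybenzene
Product: 14 methyl (2R,3R,4S)-4-[(3,4-dimethoxyphenyl)methyl]-2-(3,4,5-trimethoxyphenyl)oxolane-3-carboxylate, via alkylzinc iodide 13 (not isolated)
Conditions: Zn dust (activated with BrCH2CH2Br and Me3SiCl), DMA, 40 °C; then 12, Pd(OAc)2 (2 mol%), SPhos (4 mol%), THF, 50 °C
Reagents that add atoms: zinc, [Zn] (kept only in 13)
Why: Negishi coupling, in which zinc inserts into the primary C–I bond to give an ester-tolerant alkylzinc iodide and zerovalent palladium carrying the bulky biarylphosphine joins it to the aryl bromide by oxidative addition, transmetalation and reductive elimination faster than β-hydride elimination, forming C4a–aryl under neutral conditions that leave the ester, the benzylic ether and all three stereocentres alone.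

**Step 8**
Reactants: 14 methyl (2R,3R,4S)-4-[(3,4-dimethoxyphenyl)methyl]-2-(3,4,5-trimethoxyphenyl)oxolane-3-carboxylate
Product: 15 [(2R,3S,4S)-4-[(3,4-dimethoxyphenyl)methyl]-2-(3,4,5-trimethoxyphenyl)oxolan-3-yl]methanol (CNP0107562.1)
Conditions: LiAlH4, THF, 0 °C; NaOH/H2O work-up
Reagents that add atoms: none
Why: Hydride reduction of the methyl ester by LiAlH4 gives the primary alcohol at C3a, the aryl methyl ethers and the benzylic ring ether being inert to hydride, and addition to the carbonyl is much faster than enolisation, so C3 is not epimerised (R becomes S by priority only).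

**Compound list**
1 | (R)-paraconic acid, (3R)-5-oxooxolane-3-carboxylic acid | OC(=O)[C@H]1COC(=O)C1 | starting material
2 | (4S)-4-(hydroxymethyl)oxolan-2-one | O=C1OC[C@H](CO)C1 | intermediate
3 | 3,4,5-trimethoxybenzyl bromide | COc1cc(CBr)cc(OC)c1OC | starting material
4 | (4S)-4-{[(3,4,5-trimethoxyphenyl)methoxy]methyl}oxolan-2-one | O=C1OC[C@H](COCc2cc(OC)c(OC)c(OC)c2)C1 | intermediate
5 | (4S)-3-(trifluoroacetyl)-4-{[(3,4,5-trimethoxyphenyl)methoxy]methyl}oxolan-2-one, C3 undefined (enolisable) | O=C1OC[C@H](COCc2cc(OC)c(OC)c(OC)c2)C1C(=O)C(F)(F)F | intermediate (not isolated)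
6 | (4S)-3-diazo-4-{[(3,4,5-trimethoxyphenyl)methoxy]methyl}oxolan-2-one | O=C1OC[C@H](COCc2cc(OC)c(OC)c(OC)c2)C1=[N+]=[N-] | intermediate
7 | (1R,5S,8S)-8-(3,4,5-trimethoxyphenyl)-3,7-dioxabicyclo[3.3.0]octan-2-one, cis-fused, aryl on the concave face | O=C1OC[C@@H]2CO[C@H](c3cc(OC)c(OC)c(OC)c3)[C@@H]21 | intermediate (not isolated)
8 | (1R,5S,8R)-8-(3,4,5-trimethoxyphenyl)-3,7-dioxabicyclo[3.3.0]octan-2-one, cis-fused, aryl on the convex face | O=C1OC[C@@H]2CO[C@@H](c3cc(OC)c(OC)c(OC)c3)[C@@H]21 | intermediate
9 | potassium (2R,3R,4R)-4-(hydroxymethyl)-2-(3,4,5-trimethoxyphenyl)oxolane-3-carboxylate | OC[C@@H]1CO[C@@H](c2cc(OC)c(OC)c(OC)c2)[C@@H]1C(=O)[O-].[K+] | intermediate (not isolated)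
10 | methyl (2R,3R,4R)-4-(hydroxymethyl)-2-(3,4,5-trimethoxyphenyl)oxolane-3-carboxylate | OC[C@@H]1CO[C@@H](c2cc(OC)c(OC)c(OC)c2)[C@@H]1C(=O)OC | intermediate
11 | methyl (2R,3R,4S)-4-(iodomethyl)-2-(3,4,5-trimethoxyphenyl)oxolane-3-carboxylate | IC[C@@H]1CO[C@@H](c2cc(OC)c(OC)c(OC)c2)[C@@H]1C(=O)OC | intermediate
12 | 4-bromo-1,2-dimethoxybenzene (4-bromoveratrole) | COc1ccc(Br)cc1OC | starting material
13 | {[(3S,4R,5R)-4-(methoxycarbonyl)-5-(3,4,5-trimethoxyphenyl)oxolan-3-yl]methyl}zinc iodide | I[Zn]C[C@@H]1CO[C@@H](c2cc(OC)c(OC)c(OC)c2)[C@@H]1C(=O)OC | intermediate (not isolated)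
14 | methyl (2R,3R,4S)-4-[(3,4-dimethoxyphenyl)methyl]-2-(3,4,5-trimethoxyphenyl)oxolane-3-carboxylate | COc1ccc(C[C@@H]2CO[C@@H](c3cc(OC)c(OC)c(OC)c3)[C@@H]2C(=O)OC)cc1OC | intermediate
15 | [(2R,3S,4S)-4-[(3,4-dimethoxyphenyl)methyl]-2-(3,4,5-trimethoxyphenyl)oxolan-3-yl]methanol | COc1ccc(C[C@@H]2CO[C@@H](c3cc(OC)c(OC)c(OC)c3)[C@@H]2CO)cc1OC | target

**Total step count:** 8
**Longest linear sequence:** 8 steps (1 to 15)

**Steps most likely to fail**

Most at risk is step 4. The process that may fail is control of the C2 configuration: the two C8 epimers of the bicyclic lactone may lie close in energy, so that Lewis-acid equilibration stalls at a mixture, or the opened benzylic cation may lose a proton towards an arylidene lactone. The fallback sets out from 7 and returns at 11. The BF3·OEt2 stage is left out and the concave epimer 7 is isolated. KOH opens it to potassium (2S,3R,4R)-4-(hydroxymethyl)-2-(3,4,5-trimethoxyphenyl)oxolane-3-carboxylate F1, MeI in DMF gives methyl (2S,3R,4R)-4-(hydroxymethyl)-2-(3,4,5-trimethoxyphenyl)oxolane-3-carboxylate F2, and PPh3/I2/imidazole gives methyl (2S,3R,4S)-4-(iodomethyl)-2-(3,4,5-trimethoxyphenyl)oxolane-3-carboxylate F3. In this monocyclic oxolane the C3 ester is squeezed between two cis neighbours, so BF3·OEt2 in CH2Cl2 (ionisation of C2–O1 and reclosure by the C5 oxygen, the only nucleophile at hand once C4a carries iodide) should move the aryl group to the 2,3-trans position with a much larger driving force, which gives 11.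

Second is step 5. The process that may fail is survival of the open form: the cis γ-hydroxy ester can close back to lactone 8 during work-up or before iodination is complete. The fallback sets out from 8 and returns at 15. Aminolysis of 8 with pyrrolidine and AlMe3 in CH2Cl2 gives [(2R,3R,4R)-4-(hydroxymethyl)-2-(3,4,5-trimethoxyphenyl)oxolan-3-yl](pyrrolidin-1-yl)methanone F4, whose poor amine leaving group holds the ring open. PPh3/I2/imidazole gives [(2R,3R,4S)-4-(iodomethyl)-2-(3,4,5-trimethoxyphenyl)oxolan-3-yl](pyrrolidin-1-yl)methanone F5; the amide oxygen may intercept the activated C4a, so this iodide is used at once. Zinc insertion gives {[(3S,4R,5R)-4-(pyrrolidine-1-carbonyl)-5-(3,4,5-trimethoxyphenyl)oxolan-3-yl]methyl}zinc iodide F6, and Pd(OAc)2/SPhos coupling with 12 gives [(2R,3R,4S)-4-[(3,4-dimethoxyphenyl)methyl]-2-(3,4,5-trimethoxyphenyl)oxolan-3-yl](pyrrolidin-1-yl)methanone F7. LiEt3BH in THF then reduces the tertiary amide to the primary alcohol, which is 15.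

Third is step 2. The process that may fail is a slow silver-promoted alkylation, during which 2 can translactonise with erosion of enantiopurity, or the benzylic bromide can be lost to self-condensation. The fallback sets out from 2 and returns at 4. Compound 2 is silylated (hexamethyldisilazane, catalytic Me3SiCl) to (4R)-4-{[(trimethylsilyl)oxy]methyl}oxolan-2-one F8 (descriptor changed by priority only), which has no free hydroxyl and cannot translactonise. Reductive etherification of F8 with purchased 3,4,5-trimethoxybenzaldehyde and Et3SiH under catalytic Me3SiOTf in CH2Cl2 at −78 °C then gives 4.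

**Further compounds**
F1 | step 4 | potassium (2S,3R,4R)-4-(hydroxymethyl)-2-(3,4,5-trimethoxyphenyl)oxolane-3-carboxylate | OC[C@@H]1CO[C@H](c2cc(OC)c(OC)c(OC)c2)[C@@H]1C(=O)[O-].[K+]
F2 | step 4 | methyl (2S,3R,4R)-4-(hydroxymethyl)-2-(3,4,5-trimethoxyphenyl)oxolane-3-carboxylate | OC[C@@H]1CO[C@H](c2cc(OC)c(OC)c(OC)c2)[C@@H]1C(=O)OC
F3 | step 4 | methyl (2S,3R,4S)-4-(iodomethyl)-2-(3,4,5-trimethoxyphenyl)oxolane-3-carboxylate | IC[C@@H]1CO[C@H](c2cc(OC)c(OC)c(OC)c2)[C@@H]1C(=O)OC
F4 | step 5 | [(2R,3R,4R)-4-(hydroxymethyl)-2-(3,4,5-trimethoxyphenyl)oxolan-3-yl](pyrrolidin-1-yl)methanone | OC[C@@H]1CO[C@@H](c2cc(OC)c(OC)c(OC)c2)[C@@H]1C(=O)N3CCCC3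
F5 | step 5 | [(2R,3R,4S)-4-(iodomethyl)-2-(3,4,5-trimethoxyphenyl)oxolan-3-yl](pyrrolidin-1-yl)methanone | IC[C@@H]1CO[C@@H](c2cc(OC)c(OC)c(OC)c2)[C@@H]1C(=O)N3CCCC3
F6 | step 5 | {[(3S,4R,5R)-4-(pyrrolidine-1-carbonyl)-5-(3,4,5-trimethoxyphenyl)oxolan-3-yl]methyl}zinc iodide | I[Zn]C[C@@H]1CO[C@@H](c2cc(OC)c(OC)c(OC)c2)[C@@H]1C(=O)N3CCCC3
F7 | step 5 | [(2R,3R,4S)-4-[(3,4-dimethoxyphenyl)methyl]-2-(3,4,5-trimethoxyphenyl)oxolan-3-yl](pyrrolidin-1-yl)methanone | COc1ccc(C[C@@H]2CO[C@@H](c3cc(OC)c(OC)c(OC)c3)[C@@H]2C(=O)N4CCCC4)cc1OC
F8 | step 2 | (4R)-4-{[(trimethylsilyl)oxy]methyl}oxolan-2-one | O=C1OC[C@H](CO[Si](C)(C)C)C1
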